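The route rests on cutting ring B of the flavone back to a four-membered ring. The contiguous run C2'(OMe)–C3'(O)–C4'(H)–C5'(OH) of ring B is carried by a 4-methoxy-3-isopropoxycyclobutenone, and C1'/C6' by a 1,1-disubstituted vinyl group on its quaternary carbon. On heating, one operation opens the cyclobutenone to a dienylketene, closes the C5'–C6' bond and aromatises, giving the para-methoxyphenol pattern of ring B with every substituent placed. The precursor is racemic 4-(3,3-diethoxyprop-1-en-2-yl)-3-isopropoxy-4-methoxycyclobut-2-en-1-one; its acetal carbon later becomes C2 of the chromone, and ring A comes from a 2'-hydroxyacetophenone.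

Key step: step 3

Remark: the ring A ketone used in step 6 is taken as a purchased catalogue compound; compounds with a single stereocentre are racemic and drawn as one enantiomer.

Step 1
Reactants: 1 diisopropyl squarate (3,4-diisopropoxycyclobut-3-ene-1,2-dione)
Product: 3 3-isopropoxycyclobut-3-ene-1,2-dione, via hydride adduct 2 (not isolated)
Conditions: LiAlH(OtBu)3, THF, −78 to −20 °C; then conc. HCl, CH2Cl2, rt
Reagents that add atoms: water, O
Why: The bulky alkoxyaluminium hydride adds once (1,2-reduction) to a carbonyl of the symmetrical squarate, and strong acid then ionises the carbinol to an alkoxy-stabilised cyclobutenyl cation that takes up water and expels isopropanol, the standard acid-mediated transposition of squarate 1,2-adducts to 3-alkoxycyclobutenediones; the stereocentre of 2 is transient and racemic.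

Step 2
Reactants: 4 2-bromo-3,3-diethoxyprop-1-ene; 3 3-isopropoxycyclobut-3-ene-1,2-dione
Product: 7 (4RS)-4-(3,3-diethoxyprop-1-en-2-yl)-3-isopropoxy-4-methoxycyclobut-2-en-1-one, via vinyllithium 5 (not isolated), via lithium alkoxide 6 (not isolated)
Conditions: t-BuLi (2 equiv), Et2O, −78 °C; then 3, THF, −78 °C; then MeOTf, −78 to 0 °C
Reagents that add atoms: methyl trifluoromethanesulfonate, COS(=O)(=O)C(F)(F)F
Why: Bromine–lithium exchange gives the 2-lithioacrolein acetal, which adds 1,2 to the more electrophilic ketone-like carbonyl of 3 (the one next to the isopropoxy-bearing carbon; the other is deactivated as a vinylogous ester), and the tertiary lithium alkoxide is trapped cold by Williamson-type O-methylation with MeOTf; the quaternary centre forms as a racemate, which is immaterial because step 3 flattens it.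

Step 3
Reactants: 7 (4RS)-4-(3,3-diethoxyprop-1-en-2-yl)-3-isopropoxy-4-methoxycyclobut-2-en-1-one
Product: 10 3-(diethoxymethyl)-5-isopropoxy-4-methoxyphenol, via dienylketene 8 (not isolated), via cyclohexadienone 9 (not isolated)
Conditions: toluene (0.02 M, under argon), 110 °C
Reagents that add atoms: none
Why: Heat drives a conrotatory 4π electrocyclic opening of the bond between the carbonyl carbon and the quaternary carbon of 7 to the (Z)-dienylketene 8, whose terminal methylene carbon adds to the ketene carbon in a thermal disrotatory 6π electrocyclisation that closes the six-membered ring B through the C5'–C6' bond, and the cyclohexa-2,4-dienone 9 tautomerises irreversibly to phenol 10. This is the Moore rearrangement of 4-alkenyl-4-alkoxycyclobutenones, of the kind that delivers a hydroquinone monomethyl ether. No stereocentre is created, and the racemic quaternary centre of 7 becomes the sp2 carbon C2'. The step needs torquoselectivity: the methoxy donor on the quaternary carbon should rotate outward, as oxygen donors on cyclobutenones do, so that the vinyl group turns inward and lies cis to the ketene for closure. Regiochemistry is not at stake because the order OMe, O-isopropyl, H, OH is already written into the four-membered ring, and high dilution in a non-nucleophilic solvent should keep the ketene from being intercepted.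

Step 4
Reactants: 10 3-(diethoxymethyl)-5-isopropoxy-4-methoxyphenol
Product: 11 5-(benzyloxy)-1-(diethoxymethyl)-3-isopropoxy-2-methoxybenzene
Conditions: BnBr, K2CO3, DMF, rt
Reagents that add atoms: benzyl bromide, BrCc1ccccc1
Why: Williamson ether synthesis on the phenoxide; the acetal and the other ethers are inert to carbonate base, and capping the phenol protects ring B from iodination and oxidation in step 7.

Step 5
Reactants: 11 5-(benzyloxy)-1-(diethoxymethyl)-3-isopropoxy-2-methoxybenzene
Product: 12 5-(benzyloxy)-3-isopropoxy-2-methoxybenzaldehyde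
Conditions: 1 M HCl (cat.), THF–H2O, rt
Reagents that add atoms: water, O
Why: Acid-catalysed hydrolysis of the aryl diethyl acetal to the benzaldehyde, mild enough to leave the benzyl, isopropyl and methyl aryl ethers untouched.

Step 6
Reactants: 12 5-(benzyloxy)-3-isopropoxy-2-methoxybenzaldehyde; 13 1-(6-hydroxy-2,3,4-trimethoxyphenyl)ethan-1-one
Product: 14 (E)-3-[5-(benzyloxy)-3-isopropoxy-2-methoxyphenyl]-1-(6-hydroxy-2,3,4-trimethoxyphenyl)prop-2-en-1-one
Conditions: KOH, EtOH–H2O, rt
Reagents that add atoms: none
Why: Claisen–Schmidt (crossed aldol) condensation in which only the methyl ketone can enolise and the aldehyde cannot, and E1cB loss of water gives the conjugated E-enone as the thermodynamic alkene.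

Step 7
Reactants: 14 (E)-3-[5-(benzyloxy)-3-isopropoxy-2-methoxyphenyl]-1-(6-hydroxy-2,3,4-trimethoxyphenyl)prop-2-en-1-one
Product: 15 2-[5-(benzyloxy)-3-isopropoxy-2-methoxyphenyl]-5,6,7-trimethoxy-4H-chromen-4-one
Conditions: I2 (10 mol %), DMSO, 130 °C
Reagents that add atoms: none
Why: Iodine-catalysed oxidative cyclisation of a 2'-hydroxychalcone in DMSO (oxa-Michael closure of the phenol ortho to the ketone onto the enone, then iodination–elimination with DMSO regenerating iodine), the standard chalcone-to-flavone reaction; the only free phenol is the one that must cyclise, and the ethers on both rings are tolerated.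

Step 8
Reactants: 15 2-[5-(benzyloxy)-3-isopropoxy-2-methoxyphenyl]-5,6,7-trimethoxy-4H-chromen-4-one
Product: 16 2-(3,5-dihydroxy-2-methoxyphenyl)-5-hydroxy-6,7-dimethoxy-4H-chromen-4-one (target)
Conditions: BCl3, pentamethylbenzene, CH2Cl2, −78 to 0 °C; then MeOH, H2O
Reagents that add atoms: none
Why: Boron trichloride dealkylation, in which the peri 5-methoxy group is cleaved through a six-membered boron chelate with the C4 carbonyl, the secondary isopropyl ether and the benzyl ether are cleaved by ionisation at low temperature (the benzyl cation being taken up by pentamethylbenzene), and the unactivated methyl ethers at C6, C7 and C2' should survive.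

Compound list
1 | diisopropyl squarate (3,4-diisopropoxycyclobut-3-ene-1,2-dione) | CC(C)OC1=C(OC(C)C)C(=O)C1=O | starting material
2 | (4RS)-4-hydroxy-2,3-diisopropoxycyclobut-2-en-1-one (hydride adduct; racemic, one enantiomer drawn) | CC(C)OC1=C(OC(C)C)[C@@H](O)C1=O | intermediate
3 | 3-isopropoxycyclobut-3-ene-1,2-dione | CC(C)OC1=CC(=O)C1=O | intermediate
4 | 2-bromo-3,3-diethoxyprop-1-ene | CCOC(OCC)C(Br)=C | starting material
5 | (3,3-diethoxyprop-1-en-2-yl)lithium | [Li]C(=C)C(OCC)OCC | intermediate
6 | lithium (1RS)-1-(3,3-diethoxyprop-1-en-2-yl)-2-isopropoxy-4-oxocyclobut-2-en-1-olate (racemic, one enantiomer drawn) | [Li+].CCOC(OCC)C(=C)[C@]1([O-])C(OC(C)C)=CC1=O | intermediate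
7 | (4RS)-4-(3,3-diethoxyprop-1-en-2-yl)-3-isopropoxy-4-methoxycyclobut-2-en-1-one (racemic, one enantiomer drawn) | CCOC(OCC)C(=C)[C@]1(OC)C(OC(C)C)=CC1=O | intermediate
8 | (3Z)-5-(diethoxymethyl)-3-isopropoxy-4-methoxyhexa-1,3,5-trien-1-one (dienylketene) | O=C=C/C(OC(C)C)=C(/OC)C(=C)C(OCC)OCC | intermediate
9 | 5-(diethoxymethyl)-3-isopropoxy-4-methoxycyclohexa-2,4-dien-1-one | O=C1C=C(OC(C)C)C(OC)=C(C(OCC)OCC)C1 | intermediate
10 | 3-(diethoxymethyl)-5-isopropoxy-4-methoxyphenol | CCOC(OCC)c1cc(O)cc(OC(C)C)c1OC | intermediate
11 | 5-(benzyloxy)-1-(diethoxymethyl)-3-isopropoxy-2-methoxybenzene | CCOC(OCC)c1cc(OCc2ccccc2)cc(OC(C)C)c1OC | intermediate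
12 | 5-(benzyloxy)-3-isopropoxy-2-methoxybenzaldehyde | O=Cc1cc(OCc2ccccc2)cc(OC(C)C)c1OC | intermediate
13 | 1-(6-hydroxy-2,3,4-trimethoxyphenyl)ethan-1-one | CC(=O)c1c(O)cc(OC)c(OC)c1OC | starting material
14 | (E)-3-[5-(benzyloxy)-3-isopropoxy-2-methoxyphenyl]-1-(6-hydroxy-2,3,4-trimethoxyphenyl)prop-2-en-1-one | COc1cc(O)c(C(=O)/C=C/c2cc(OCc3ccccc3)cc(OC(C)C)c2OC)c(OC)c1OC | intermediate
15 | 2-[5-(benzyloxy)-3-isopropoxy-2-methoxyphenyl]-5,6,7-trimethoxy-4H-chromen-4-one | COc1cc2oc(-c3cc(OCc4ccccc4)cc(OC(C)C)c3OC)cc(=O)c2c(OC)c1OC | intermediate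
16 | 2-(3,5-dihydroxy-2-methoxyphenyl)-5-hydroxy-6,7-dimethoxy-4H-chromen-4-one | COc1cc2oc(-c3cc(O)cc(O)c3OC)cc(=O)c2c(O)c1OC | target

Total step count: 8
Longest linear sequence: 8 steps (1 to 16; 4 and 13 are purchased)

Steps most likely to fail

Step 3. The ring opening may proceed with incomplete outward rotation of the small methoxy group, or the tertiary, doubly allylic methyl ether may ionise before the ring opens, so that the ketene never meets the vinyl group. The fallback takes the methyl group out of the pericyclic step; it sets out from lithium alkoxide 6 and comes back to the route at 11. The cold solution of 6 is silylated with TBSOTf instead of being methylated, which should give (4RS)-4-[(tert-butyldimethylsilyl)oxy]-4-(3,3-diethoxyprop-1-en-2-yl)-3-isopropoxycyclobut-2-en-1-one F1, whose bulky silyloxy donor is the group that rotates outward. Thermolysis in toluene should then give 4-[(tert-butyldimethylsilyl)oxy]-3-(diethoxymethyl)-5-isopropoxyphenol F2. Its free phenol is benzylated under neutral Mitsunobu conditions (BnOH, PPh3, DIAD, THF) to [4-(benzyloxy)-2-(diethoxymethyl)-6-isopropoxyphenoxy](tert-butyl)dimethylsilane F3. TBAF in THF then releases 4-(benzyloxy)-2-(diethoxymethyl)-6-isopropoxyphenol F4, and MeI with K2CO3 in DMF methylates the now unambiguous oxygen to give 11.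

Step 2. The congested tertiary lithium alkoxide may be methylated incompletely or may begin to ring-open as the mixture warms, and MeOTf may be consumed by the ethereal solvent. The fallback separates addition from etherification; it sets out from 6 and comes back at 7. The cold solution of 6 is quenched with aqueous NH4Cl and (4RS)-4-(3,3-diethoxyprop-1-en-2-yl)-4-hydroxy-3-isopropoxycyclobut-2-en-1-one F5 is isolated. This carbinol is then methylated without strong base by MeI and Ag2O in MeCN at rt to give 7.

Step 8. While the benzyl ether is being cleaved, dealkylation may run on to the 6-methoxy or 2'-methoxy group, or benzyl cations may alkylate the electron-rich ring B. The fallback makes the deprotection orthogonal; it sets out from 15 and comes back at 16. Hydrogenolysis (H2, Pd/C, EtOAc, rt) removes only the benzyl group and should give 2-(5-hydroxy-3-isopropoxy-2-methoxyphenyl)-5,6,7-trimethoxy-4H-chromen-4-one F6. A short treatment with BCl3 in CH2Cl2 at −78 to 0 °C then has to cleave only the chelated 5-methoxy group and the isopropyl ether next to the 2'-methoxy group, giving 16.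

Further compounds
F1 | step 3 | (4RS)-4-[(tert-butyldimethylsilyl)oxy]-4-(3,3-diethoxyprop-1-en-2-yl)-3-isopropoxycyclobut-2-en-1-one (racemic, one enantiomer drawn) | CCOC(OCC)C(=C)[C@]1(O[Si](C)(C)C(C)(C)C)C(OC(C)C)=CC1=O
F2 | step 3 | 4-[(tert-butyldimethylsilyl)oxy]-3-(diethoxymethyl)-5-isopropoxyphenol | CCOC(OCC)c1cc(O)cc(OC(C)C)c1O[Si](C)(C)C(C)(C)C
F3 | step 3 | [4-(benzyloxy)-2-(diethoxymethyl)-6-isopropoxyphenoxy](tert-butyl)dimethylsilane | CCOC(OCC)c1cc(OCc2ccccc2)cc(OC(C)C)c1O[Si](C)(C)C(C)(C)C
F4 | step 3 | 4-(benzyloxy)-2-(diethoxymethyl)-6-isopropoxyphenol | CCOC(OCC)c1cc(OCc2ccccc2)cc(OC(C)C)c1O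
F5 | step 2 | (4RS)-4-(3,3-diethoxyprop-1-en-2-yl)-4-hydroxy-3-isopropoxycyclobut-2-en-1-one (racemic, one enantiomer drawn) | CCOC(OCC)C(=C)[C@]1(O)C(OC(C)C)=CC1=O
F6 | step 8 | 2-(5-hydroxy-3-isopropoxy-2-methoxyphenyl)-5,6,7-trimethoxy-4H-chromen-4-one | COc1cc2oc(-c3cc(O)cc(OC(C)C)c3OC)cc(=O)c2c(OC)c1OC
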